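Lignan numbering is used: C7 carries ring A (guaiacyl), C7' carries ring B (3-hydroxy-4,5-dimethoxyphenyl), C8 and C8' are the ring-fusion carbons, and the ethers are C7–O–C9' and C7'–O–C9.
Retrosynthesis: cut the two benzylic ether bonds C7–O and C7'–O, then C8'–C7' (lactone aldol with the ring B aldehyde), then C7–aryl (ring A metal reagent on an aldehyde), and last C8–C8' together with a throw-away C9–C8' bond of a cyclopropane.
Enabling feature: the branched unit C7–C8(–C9)–C8'–C9' is furan C3–C4(–C5) of methyl furan-2-carboxylate plus the two carbons of ethyl diazoacetate, so asymmetric cyclopropanation of the furan C4=C5 bond delivers it with C8 fixed.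
Forward: cyclopropane on the dearomatised furan, ozonolysis, ring A addition, silyl cap on C7–OH, retro-aldol opening with reduction to the C9'–O–C9 lactone, aldol, LiAlH4, then one acid step closes ring C7–O–C9' and then ring C7'–O–C9, and the benzyl ethers are removed.
Stereochemistry: C8 from the ligand-controlled cyclopropanation; C8' from the trans aldol on the lactone; C7 and C7' from kinetic exo closure of the benzylic cations on the cis-fused frame.

Key step: step 1

Assumption: the (R,R)-enantiomer of 2,2'-isopropylidenebis(4-isopropyl-2-oxazoline) is taken as the ligand that gives the (1R,5R,6R) adduct; if the sense of induction is the reverse, the (S,S)-ligand is used.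

Step 1
Reactants: 1 methyl furan-2-carboxylate; 2 ethyl diazoacetate
Product: 3 6-ethyl 3-methyl (1R,5R,6R)-2-oxabicyclo[3.1.0]hex-3-ene-3,6-dicarboxylate
Conditions: Cu(OTf)2 (1 mol %), (R,R)-2,2'-isopropylidenebis(4-isopropyl-2-oxazoline) (1.2 mol %), PhNHNH2 (1 mol %), CH2Cl2, 0 °C, slow addition of 2; recrystallisation
Reagents that add atoms: none
Why: Phenylhydrazine reduces Cu(OTf)2 to the monovalent copper bis(oxazoline) complex, which decomposes 2 with loss of N2 to an electrophilic copper carbene that adds to the furan C4=C5 bond in one concerted, asynchronous (2+1) step. The closest known reaction type is the copper bis(oxazoline) asymmetric cyclopropanation of furan-2-carboxylates with diazoacetates. The cyclopropane closes by this intermolecular (2+1) cycloaddition, suprafacial on the alkene, so C1 and C5 are necessarily cis-fused and the furan is dearomatised to an enol ether. C1 and C5 are set together by the furan enantioface that the C2-symmetric ligand leaves open, and C6 by the exo approach in which the carbene ester points away from the ring. Site selectivity (C4=C5 over C2=C3) comes from the furan ester, which makes its own double bond electron-poor and hindered, and the same deactivation should protect the product from a second addition. Crystallisation of 3 is planned to remove the minor enantiomer.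

Step 2
Reactants: 3 6-ethyl 3-methyl (1R,5R,6R)-2-oxabicyclo[3.1.0]hex-3-ene-3,6-dicarboxylate
Product: 4 ethyl (1R,2R,3R)-2-formyl-3-[(2-methoxy-2-oxoacetyl)oxy]cyclopropane-1-carboxylate
Conditions: O3, CH2Cl2, −78 °C; then Me2S, −78 °C → rt
Reagents that add atoms: ozone, [O-][O+]=O
Why: Ozonolysis with reductive work-up cleaves the only remaining C=C bond, so furan C3 becomes the C7 aldehyde and furan C2 the oxalate carbonyl on the C9 oxygen, while the three cyclopropane stereocentres are untouched.

Step 3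
Reactants: 5 4-bromo-2-methoxyphenol
Product: 6 1-(benzyloxy)-4-bromo-2-methoxybenzene
Conditions: BnBr, K2CO3, DMF, rt
Reagents that add atoms: benzyl bromide, BrCc1ccccc1
Why: Williamson ether synthesis on the phenoxide gives a benzyl ether that should withstand the organometallic, hydride and acid steps and fall only in the last step.

Step 4
Reactants: 6 1-(benzyloxy)-4-bromo-2-methoxybenzene; 4 ethyl (1R,2R,3R)-2-formyl-3-[(2-methoxy-2-oxoacetyl)oxy]cyclopropane-1-carboxylate
Product: 9 ethyl (1R,2S,3R)-2-[(S)-[4-(benzyloxy)-3-methoxyphenyl](hydroxy)methyl]-3-[(2-methoxy-2-oxoacetyl)oxy]cyclopropane-1-carboxylate, via aryllithium 7 (not isolated), via aryltitanium 8 (not isolated)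
Conditions: 6, n-BuLi, THF, −78 °C; ClTi(OiPr)3, −78 → −40 °C; 4, −78 °C; cold aq. NH4Cl
Reagents that add atoms: none
Why: Bromine–lithium exchange and transmetalation give an aryltitanium triisopropoxide, which should add to the aldehyde and spare the ester and oxalate carbonyls at low temperature (organotitanium carbonyl addition), and the C7 carbinol centre is set by Felkin–Anh control from the adjacent cyclopropane centre C8, in the sense that places ring A as in the target.

Step 5
Reactants: 9 ethyl (1R,2S,3R)-2-[(S)-[4-(benzyloxy)-3-methoxyphenyl](hydroxy)methyl]-3-[(2-methoxy-2-oxoacetyl)oxy]cyclopropane-1-carboxylate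
Product: 10 ethyl (1R,2R,3R)-2-[(S)-[4-(benzyloxy)-3-methoxyphenyl][(tert-butyldimethylsilyl)oxy]methyl]-3-[(2-methoxy-2-oxoacetyl)oxy]cyclopropane-1-carboxylate
Conditions: TBSOTf, 2,6-lutidine, CH2Cl2, −78 °C
Reagents that add atoms: tert-butyldimethylsilyl trifluoromethanesulfonate, CC(C)(C)[Si](C)(C)OS(=O)(=O)C(F)(F)F
Why: Silyl triflate silylation with a hindered pyridine base caps the C7 hydroxyl without touching the base-labile oxalate, so that this oxygen cannot capture the C9' ester when the cyclopropane is opened.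

Step 6
Reactants: 10 ethyl (1R,2R,3R)-2-[(S)-[4-(benzyloxy)-3-methoxyphenyl][(tert-butyldimethylsilyl)oxy]methyl]-3-[(2-methoxy-2-oxoacetyl)oxy]cyclopropane-1-carboxylate
Product: 13 (4R)-4-[(S)-[4-(benzyloxy)-3-methoxyphenyl][(tert-butyldimethylsilyl)oxy]methyl]dihydrofuran-2(3H)-one, via formyl ester 11 (not isolated), via hydroxy ester 12 (not isolated)
Conditions: Et3N, MeOH, 0 °C; then NaBH4, 0 °C; then PPTS (cat.), CH2Cl2, rt
Reagents that add atoms: none
Why: Methanolysis of the oxalate frees a cyclopropanol whose oxygen pushes open the C9–C8' bond toward the ester (retro-aldol opening of a donor–acceptor cyclopropane), the C9 aldehyde is reduced by NaBH4 before it can epimerise at C8, and the new primary hydroxyl lactonises onto the C9' ester, so no new stereocentre forms and C8 is carried over unchanged.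

Step 7
Reactants: 14 3-hydroxy-4,5-dimethoxybenzaldehyde
Product: 15 3-(benzyloxy)-4,5-dimethoxybenzaldehyde
Conditions: BnBr, K2CO3, DMF, rt
Reagents that add atoms: benzyl bromide, BrCc1ccccc1
Why: Williamson ether synthesis masks the ring B phenol so that it cannot quench the enolate in the next step.

Step 8
Reactants: 13 (4R)-4-[(S)-[4-(benzyloxy)-3-methoxyphenyl][(tert-butyldimethylsilyl)oxy]methyl]dihydrofuran-2(3H)-one; 15 3-(benzyloxy)-4,5-dimethoxybenzaldehyde
Product: 17 (3S,4R)-3-[[3-(benzyloxy)-4,5-dimethoxyphenyl](hydroxy)methyl]-4-[(S)-[4-(benzyloxy)-3-methoxyphenyl][(tert-butyldimethylsilyl)oxy]methyl]dihydrofuran-2(3H)-one (both C7' epimers), via lithium enolate 16 (not isolated)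
Conditions: LiN(iPr)2 (LDA, commercial solution), THF, −78 °C; 15, −78 °C; AcOH, −78 °C
Reagents that add atoms: none
Why: In this lithium enolate aldol addition the aldehyde should approach the planar lactone enolate on the face opposite the bulky silyloxybenzyl group at C8, which sets C8' trans to it (the relationship that permits cis ring fusion), while the carbinol centre C7' is not controlled and both epimers are carried on because step 10 re-forms it.

Step 9
Reactants: 17 (3S,4R)-3-[[3-(benzyloxy)-4,5-dimethoxyphenyl](hydroxy)methyl]-4-[(S)-[4-(benzyloxy)-3-methoxyphenyl][(tert-butyldimethylsilyl)oxy]methyl]dihydrofuran-2(3H)-one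
Product: 18 (2R,3R)-2-[[3-(benzyloxy)-4,5-dimethoxyphenyl](hydroxy)methyl]-3-[(S)-[4-(benzyloxy)-3-methoxyphenyl][(tert-butyldimethylsilyl)oxy]methyl]butane-1,4-diol (both C7' epimers)
Conditions: LiAlH4, THF, 0 °C; aqueous work-up
Reagents that add atoms: none
Why: LiAlH4 reduction of the lactone to the 1,4-diol should be faster than retro-aldol of the aluminium alkoxide at 0 °C and leaves the silyl ether, the benzyl ethers and the C8 and C8' centres unchanged.

Step 10
Reactants: 18 (2R,3R)-2-[[3-(benzyloxy)-4,5-dimethoxyphenyl](hydroxy)methyl]-3-[(S)-[4-(benzyloxy)-3-methoxyphenyl][(tert-butyldimethylsilyl)oxy]methyl]butane-1,4-diol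
Product: 20 (1S,3aR,4S,6aR)-1-[4-(benzyloxy)-3-methoxyphenyl]-4-[3-(benzyloxy)-4,5-dimethoxyphenyl]tetrahydro-1H,3H-furo[3,4-c]furan, via tetrahydrofuran diol 19 (not isolated)
Conditions: CSA (0.2 equiv), CH2Cl2, 0 °C → rt, stopped as soon as 19 is consumed
Reagents that add atoms: none
Why: The acid ionises first the C7 silyl ether and then the C7' carbinol to aryl-stabilised benzylic cations, each trapped 5-exo by the primary hydroxyl of the other arm (SN1 cyclodehydration of a lignan tetraol to a furofuran); C7 and C7' are set under kinetic control because each aryl group closes trans to the substituent on the neighbouring ring-fusion carbon and away from the concave face, and the cis fusion is dictated by the C8 and C8' centres already in place.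

Step 11
Reactants: 20 (1S,3aR,4S,6aR)-1-[4-(benzyloxy)-3-methoxyphenyl]-4-[3-(benzyloxy)-4,5-dimethoxyphenyl]tetrahydro-1H,3H-furo[3,4-c]furan
Product: 21 5-[(1S,3aR,4S,6aR)-4-(4-hydroxy-3-methoxyphenyl)tetrahydro-1H,3H-furo[3,4-c]furan-1-yl]-2,3-dimethoxyphenol
Conditions: H2 (1 atm), 10% Pd/C, EtOAc, rt, stopped at complete debenzylation
Reagents that add atoms: none
Why: Catalytic hydrogenolysis should cleave the two aryl benzyl ethers well before the benzylic ether bonds of the bicyclic core under neutral conditions, freeing both phenols without touching a stereocentre.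

Compound list
1 | methyl furan-2-carboxylate | COC(=O)c1ccco1 | starting material
2 | ethyl diazoacetate | CCOC(=O)C=[N+]=[N-] | starting material
3 | 6-ethyl 3-methyl (1R,5R,6R)-2-oxabicyclo[3.1.0]hex-3-ene-3,6-dicarboxylate (ester at C6 exo) | CCOC(=O)[C@@H]1[C@H]2C=C(C(=O)OC)O[C@@H]12 | intermediate
4 | ethyl (1R,2R,3R)-2-formyl-3-[(2-methoxy-2-oxoacetyl)oxy]cyclopropane-1-carboxylate (formyl and oxalyloxy cis, ester trans to both) | CCOC(=O)[C@@H]1[C@@H](C=O)[C@H]1OC(=O)C(=O)OC | intermediate
5 | 4-bromo-2-methoxyphenol | COc1cc(Br)ccc1O | starting material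
6 | 1-(benzyloxy)-4-bromo-2-methoxybenzene | COc1cc(Br)ccc1OCc1ccccc1 | intermediate
7 | [4-(benzyloxy)-3-methoxyphenyl]lithium (formed in the flask) | [Li]c1ccc(OCc2ccccc2)c(OC)c1 | intermediate
8 | [4-(benzyloxy)-3-methoxyphenyl]titanium triisopropoxide (formed in the flask) | CC(C)O[Ti](OC(C)C)(OC(C)C)c1ccc(OCc2ccccc2)c(OC)c1 | intermediate
9 | ethyl (1R,2S,3R)-2-[(S)-[4-(benzyloxy)-3-methoxyphenyl](hydroxy)methyl]-3-[(2-methoxy-2-oxoacetyl)oxy]cyclopropane-1-carboxylate | CCOC(=O)[C@@H]1[C@@H]([C@H](O)c2ccc(OCc3ccccc3)c(OC)c2)[C@H]1OC(=O)C(=O)OC | intermediate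
10 | ethyl (1R,2R,3R)-2-[(S)-[4-(benzyloxy)-3-methoxyphenyl][(tert-butyldimethylsilyl)oxy]methyl]-3-[(2-methoxy-2-oxoacetyl)oxy]cyclopropane-1-carboxylate | CCOC(=O)[C@@H]1[C@@H]([C@H](O[Si](C)(C)C(C)(C)C)c2ccc(OCc3ccccc3)c(OC)c2)[C@H]1OC(=O)C(=O)OC | intermediate
11 | ethyl (3S,4S)-4-[4-(benzyloxy)-3-methoxyphenyl]-4-[(tert-butyldimethylsilyl)oxy]-3-formylbutanoate (formed in the flask) | CCOC(=O)C[C@H](C=O)[C@H](O[Si](C)(C)C(C)(C)C)c1ccc(OCc2ccccc2)c(OC)c1 | intermediate
12 | ethyl (3R,4S)-4-[4-(benzyloxy)-3-methoxyphenyl]-4-[(tert-butyldimethylsilyl)oxy]-3-(hydroxymethyl)butanoate (formed in the flask) | CCOC(=O)C[C@H](CO)[C@H](O[Si](C)(C)C(C)(C)C)c1ccc(OCc2ccccc2)c(OC)c1 | intermediate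
13 | (4R)-4-[(S)-[4-(benzyloxy)-3-methoxyphenyl][(tert-butyldimethylsilyl)oxy]methyl]dihydrofuran-2(3H)-one | O=C1C[C@H](CO1)[C@H](O[Si](C)(C)C(C)(C)C)c1ccc(OCc2ccccc2)c(OC)c1 | intermediate
14 | 3-hydroxy-4,5-dimethoxybenzaldehyde | COc1cc(C=O)cc(O)c1OC | starting material
15 | 3-(benzyloxy)-4,5-dimethoxybenzaldehyde | COc1cc(C=O)cc(OCc2ccccc2)c1OC | intermediate
16 | lithium enolate of 13 (formed in the flask) | [Li]OC1=C[C@H](CO1)[C@H](O[Si](C)(C)C(C)(C)C)c1ccc(OCc2ccccc2)c(OC)c1 | intermediate
17 | (3S,4R)-3-[[3-(benzyloxy)-4,5-dimethoxyphenyl](hydroxy)methyl]-4-[(S)-[4-(benzyloxy)-3-methoxyphenyl][(tert-butyldimethylsilyl)oxy]methyl]dihydrofuran-2(3H)-one, both epimers at the C7' carbinol carbon | O=C1OC[C@H]([C@H](O[Si](C)(C)C(C)(C)C)c2ccc(OCc3ccccc3)c(OC)c2)[C@H]1C(O)c1cc(OC)c(OC)c(OCc2ccccc2)c1 | intermediate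
18 | (2R,3R)-2-[[3-(benzyloxy)-4,5-dimethoxyphenyl](hydroxy)methyl]-3-[(S)-[4-(benzyloxy)-3-methoxyphenyl][(tert-butyldimethylsilyl)oxy]methyl]butane-1,4-diol, both epimers at the C7' carbinol carbon | OC[C@H]([C@H](O[Si](C)(C)C(C)(C)C)c1ccc(OCc2ccccc2)c(OC)c1)[C@H](CO)C(O)c1cc(OC)c(OC)c(OCc2ccccc2)c1 | intermediate
19 | [(2S,3R,4R)-2-[4-(benzyloxy)-3-methoxyphenyl]-4-[[3-(benzyloxy)-4,5-dimethoxyphenyl](hydroxy)methyl]tetrahydrofuran-3-yl]methanol, both epimers at the C7' carbinol carbon (formed in the flask) | COc1cc([C@H]2OC[C@H](C(O)c3cc(OCc4ccccc4)c(OC)c(OC)c3)[C@@H]2CO)ccc1OCc1ccccc1 | intermediate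
20 | (1S,3aR,4S,6aR)-1-[4-(benzyloxy)-3-methoxyphenyl]-4-[3-(benzyloxy)-4,5-dimethoxyphenyl]tetrahydro-1H,3H-furo[3,4-c]furan | COc1cc([C@H]2OC[C@H]3[C@@H]2CO[C@@H]3c2cc(OCc4ccccc4)c(OC)c(OC)c2)ccc1OCc1ccccc1 | intermediate
21 | 5-[(1S,3aR,4S,6aR)-4-(4-hydroxy-3-methoxyphenyl)tetrahydro-1H,3H-furo[3,4-c]furan-1-yl]-2,3-dimethoxyphenol | COc1cc([C@H]2OC[C@H]3[C@@H]2CO[C@@H]3c2cc(O)c(OC)c(OC)c2)ccc1O | target

Total step count: 11. Longest linear sequence: 9 steps (steps 1, 2, 4, 5, 6, 8, 9, 10, 11); steps 3 and 7 are one-step side branches.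

Steps most likely to fail

Step 10. The exo preference may be eroded if the closed benzylic ethers re-ionise and drift toward the endo aryl epimers. The C7 cation may also be caught by the C7' hydroxyl, giving a 2,5-diaryltetrahydrofuran, or a benzylic cation may attack the other arene in a Friedel–Crafts closure. The fallback makes the closure stereospecific and sets out from aldol mixture 17. Dess–Martin periodinane should convert both epimers into the single β-keto lactone F1. Zn(BH4)2 in ether should then reduce it under chelation control to the syn carbinol F2, which has the 7'S configuration. LiAlH4 gives the silyl triol F3 and Bu4NF the tetraol F4. MsCl in pyridine at 0 °C should sulfonylate the two primary hydroxyls selectively to the bis(methanesulfonate) F5. On warming, the benzylic hydroxyls displace the sulfonates at C9 and C9' with retention at C7 and C7', and the sequence returns to 20.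

Step 6. While the open-chain aldehyde is exposed to base it may epimerise at C8 or lose the silyloxy group by elimination before the hydride arrives, and the lactonisation may stall at the hydroxy ester. The fallback keeps the aldehyde inside a ring and sets out from carbinol 9. Ba(OH)2·8H2O in MeOH at 0 °C removes the oxalate; the cyclopropanol opens and lactonises through the free C7 hydroxyl to the trans formyl lactone F6. NaBH4 gives the hydroxymethyl lactone F7. MeNHOMe·HCl with AlMe3 opens the lactone to the dihydroxy amide F8, and TBSOTf with 2,6-lutidine gives the bis(silyl) ether F9. HF·pyridine removes the primary silyl group, and the freed C9 hydroxyl closes on the amide under PPTS, which returns to 13.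

Step 4. The aryl metal may attack the oxalate carbonyls, or the oxalyl group may shift to the new titanium alkoxide and trigger early opening of the cyclopropane. The fallback delivers the aryl group by a Nozaki–Hiyama–Kishi reaction and sets out from bromide 6. NaI with catalytic CuI and N,N'-dimethylethylenediamine in dioxane (aromatic Finkelstein exchange) gives the aryl iodide F10. F10 and aldehyde 4 are then combined with CrCl2 and catalytic NiCl2 in DMF at room temperature. The arylchromium species adds only to aldehydes and leaves a weakly basic chromium alkoxide, and the sequence returns to 9.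

Further compounds
F1 | step 10 | (3S,4R)-3-[3-(benzyloxy)-4,5-dimethoxybenzoyl]-4-[(S)-[4-(benzyloxy)-3-methoxyphenyl][(tert-butyldimethylsilyl)oxy]methyl]dihydrofuran-2(3H)-one | O=C1OC[C@H]([C@H](O[Si](C)(C)C(C)(C)C)c2ccc(OCc3ccccc3)c(OC)c2)[C@H]1C(=O)c1cc(OC)c(OC)c(OCc2ccccc2)c1
F2 | step 10 | (3S,4R)-3-[(S)-[3-(benzyloxy)-4,5-dimethoxyphenyl](hydroxy)methyl]-4-[(S)-[4-(benzyloxy)-3-methoxyphenyl][(tert-butyldimethylsilyl)oxy]methyl]dihydrofuran-2(3H)-one | O=C1OC[C@H]([C@H](O[Si](C)(C)C(C)(C)C)c2ccc(OCc3ccccc3)c(OC)c2)[C@H]1[C@H](O)c1cc(OC)c(OC)c(OCc2ccccc2)c1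
F3 | step 10 | (2R,3R)-2-[(S)-[3-(benzyloxy)-4,5-dimethoxyphenyl](hydroxy)methyl]-3-[(S)-[4-(benzyloxy)-3-methoxyphenyl][(tert-butyldimethylsilyl)oxy]methyl]butane-1,4-diol | OC[C@H]([C@H](O[Si](C)(C)C(C)(C)C)c1ccc(OCc2ccccc2)c(OC)c1)[C@H](CO)[C@H](O)c1cc(OC)c(OC)c(OCc2ccccc2)c1
F4 | step 10 | (1S,2R,3R,4S)-1-[4-(benzyloxy)-3-methoxyphenyl]-4-[3-(benzyloxy)-4,5-dimethoxyphenyl]-2,3-bis(hydroxymethyl)butane-1,4-diol | OC[C@H]([C@H](O)c1ccc(OCc2ccccc2)c(OC)c1)[C@H](CO)[C@H](O)c1cc(OC)c(OC)c(OCc2ccccc2)c1
F5 | step 10 | (2R,3R)-2-[(S)-[3-(benzyloxy)-4,5-dimethoxyphenyl](hydroxy)methyl]-3-[(S)-[4-(benzyloxy)-3-methoxyphenyl](hydroxy)methyl]butane-1,4-diyl dimethanesulfonate | CS(=O)(=O)OC[C@H]([C@H](O)c1ccc(OCc2ccccc2)c(OC)c1)[C@H](COS(C)(=O)=O)[C@H](O)c1cc(OC)c(OC)c(OCc2ccccc2)c1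
F6 | step 6 | (2S,3S)-2-[4-(benzyloxy)-3-methoxyphenyl]-5-oxotetrahydrofuran-3-carbaldehyde (aryl and formyl trans) | O=C[C@H]1CC(=O)O[C@@H]1c1ccc(OCc2ccccc2)c(OC)c1
F7 | step 6 | (4R,5S)-5-[4-(benzyloxy)-3-methoxyphenyl]-4-(hydroxymethyl)dihydrofuran-2(3H)-one | OC[C@H]1CC(=O)O[C@@H]1c1ccc(OCc2ccccc2)c(OC)c1
F8 | step 6 | (3R,4S)-4-[4-(benzyloxy)-3-methoxyphenyl]-4-hydroxy-3-(hydroxymethyl)-N-methoxy-N-methylbutanamide | CON(C)C(=O)C[C@H](CO)[C@H](O)c1ccc(OCc2ccccc2)c(OC)c1
F9 | step 6 | (3R,4S)-4-[4-(benzyloxy)-3-methoxyphenyl]-4-[(tert-butyldimethylsilyl)oxy]-3-[[(tert-butyldimethylsilyl)oxy]methyl]-N-methoxy-N-methylbutanamide | CON(C)C(=O)C[C@H](CO[Si](C)(C)C(C)(C)C)[C@H](O[Si](C)(C)C(C)(C)C)c1ccc(OCc2ccccc2)c(OC)c1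
F10 | step 4 | 1-(benzyloxy)-4-iodo-2-methoxybenzene | COc1cc(I)ccc1OCc1ccccc1
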